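**Strategy**

The route rests on reading the C1 ketone and the C8 oxygen, 1,4-related through C10 and C9 of the ten-membered ring, as the two ends of an ester. The key precursor is therefore a nine-membered lactone (C1 acyl on O8), already fused to the butenolide and carrying the epoxide, with a 2-iodopropyl arm (C9, C10, C14) on C8. SmI2 turns both C10 iodide epimers into one configurationally labile alkylsamarium that attacks C1 through a five-membered transition state, forming the C1–C10 bond and setting C10 stereoconvergently; collapse of the bridged hemiketalate converts the lactone into the ten-membered carbocycle and frees the C8 hydroxyl for tigloylation.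

Key step: step 14

Remark: atom labels follow germacrane numbering (ring C1–C10; C11 and C12 butenolide carbons; C13 acetoxymethyl carbon; C14 methyl on C10; C15 methyl on C4); TBS = tert-butyldimethylsilyl. In this numbering the target is (4R,5S,6S,8S,10R) with a cis-fused 4,5-epoxide (C3 and C6 on the same side), which is why nerol and not geraniol is used.
Assumption: methyl 3-[(tert-butyldimethylsilyl)oxy]propanoate (7) is taken as a purchased reagent.

**Route**

Step 1
Reactants: 1 nerol
Product: 2 (2S,3R)-2,3-epoxynerol
Conditions: Ti(OiPr)4 (10 mol %), L-(+)-diethyl tartrate, t-BuOOH, 4 Å MS, CH2Cl2, −20 °C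
Reagents that add atoms: tert-butyl hydroperoxide, CC(C)(C)OO
Why: Katsuki–Sharpless asymmetric epoxidation of the Z allylic alcohol, in which the L-(+)-tartrate titanium complex delivers oxygen to the face that gives the (2S,3R)-epoxide (later C5 and C4), while the remote trisubstituted alkene, which cannot bind through a hydroxyl, is left alone.

Step 2
Reactants: 2 (2S,3R)-2,3-epoxynerol
Product: 3 (2R,3R)-epoxy aldehyde
Conditions: Dess–Martin periodinane, NaHCO3, CH2Cl2, 0 → 25 °C
Reagents that add atoms: none
Why: Dess–Martin oxidation under bicarbonate buffer should stop at the aldehyde without opening the epoxide or epimerising the oxirane carbon, whose C–H is not readily enolised.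

Step 3
Reactants: 4 methyl (S)-glycidate
Product: 5 methyl (2S)-2-hydroxypent-4-enoate
Conditions: CH2=CHMgBr, CuBr·SMe2 (10 mol %), THF, −78 → −40 °C; aq. NH4Cl
Reagents that add atoms: vinylmagnesium bromide, C=C[Mg]Br
Why: Copper-catalysed SN2 opening of the epoxide at its unsubstituted carbon should outrun addition to the ester at low temperature, and the stereocentre (later C8) is not touched and stays S.

Step 4
Reactants: 5 methyl (2S)-2-hydroxypent-4-enoate
Product: 6 TBS ether of 5
Conditions: TBSCl, imidazole, DMF, 25 °C
Reagents that add atoms: tert-butyldimethylsilyl chloride, CC(C)(C)[Si](C)(C)Cl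
Why: Standard silylation of the secondary hydroxyl, needed so that the α-oxygenated ester can serve as the acyl donor in the next step.

Step 5
Reactants: 6 TBS ether of 5; 7 methyl 3-[(TBS)oxy]propanoate
Product: 9 β-keto ester, via lithium ester enolate 8 (not isolated)
Conditions: LiN(iPr)2 (2.1 equiv), 7 (2.1 equiv), THF, −78 °C; then 6, −78 → −40 °C; aq. NH4Cl
Reagents that add atoms: none
Why: Crossed Claisen condensation in which the activated α-silyloxy ester is acylated faster than it is deprotonated and the product is held as its enolate, so the C8 centre should keep its configuration; the new centre at C11 is of no consequence because it becomes sp2 in step 6.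

Step 6
Reactants: 9 β-keto ester
Product: 10 (Z)-enol triflate
Conditions: Tf2O, sat. aq. LiOH, hexanes, 5 °C
Reagents that add atoms: trifluoromethanesulfonic anhydride, O=S(=O)(OS(=O)(=O)C(F)(F)F)C(F)(F)F
Why: O-triflation of the chelated lithium Z-enolate of the β-keto ester places OTf cis to CO2Me, the geometry that later lets the C6 alkoxide reach C12.

Step 7
Reactants: 3 (2R,3R)-epoxy aldehyde; 10 (Z)-enol triflate
Product: 12 bis-silyl butenolide, via open hydroxy ester 11 (not isolated)
Conditions: CrCl2 (6 equiv), NiCl2 (2 mol %), DMF, 25 °C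
Reagents that add atoms: none
Why: Nozaki–Hiyama–Kishi coupling in which nickel inserts into the C–OTf bond, transmetalation to chromium gives an alkenylchromium that adds to the aldehyde anti to the oxirane C–O bond (polar Felkin–Anh control, setting 6S), and the cis-disposed alkoxide then closes the butenolide with loss of methanol.

Step 8
Reactants: 12 bis-silyl butenolide
Product: 13 C8,C13 diol
Conditions: HF·pyridine, pyridine, THF, 0 → 25 °C
Reagents that add atoms: none
Why: Buffered fluoride cleavage of both silyl ethers, conditions under which the epoxide, the butenolide and the two alkenes should survive.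

Step 9
Reactants: 13 C8,C13 diol
Product: 14 C13 monoacetate
Conditions: AcCl, 2,4,6-collidine, CH2Cl2, −78 °C
Reagents that add atoms: acetyl chloride, CC(=O)Cl
Why: Kinetically selective acylation in which the unhindered primary allylic C13 hydroxyl reacts at low temperature while the secondary C8 hydroxyl next to the tetrasubstituted alkene stays free for the later lactonisation.

Step 10
Reactants: 14 C13 monoacetate
Product: 16 seco aldehyde, via secondary ozonide 15 (not isolated)
Conditions: O3, CH2Cl2, −78 °C (Sudan Red 7B end-point); then PPh3, −78 → 25 °C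
Reagents that add atoms: ozone, [O-][O+]=O
Why: Chemoselective ozonolysis in which the electron-rich trisubstituted alkene should react well ahead of the monosubstituted vinyl group and the electron-poor tetrasubstituted butenolide alkene, as in the classical selective cleavage of citronellene.

Step 11
Reactants: 16 seco aldehyde
Product: 17 seco acid
Conditions: NaClO2, NaH2PO4, 2-methyl-2-butene, t-BuOH/H2O, 0 °C; work-up at pH 5–6 and immediate conversion to the triethylammonium salt
Reagents that add atoms: sodium chlorite, [Na+].[O-]Cl=O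
Why: Pinnick oxidation converts the aldehyde into the acid without touching the free secondary alcohol, the alkenes (hypochlorite is scavenged) or the stereocentres; the γ,δ-epoxy acid is kept as its salt so that the carboxyl does not open the oxirane at C4.

Step 12
Reactants: 17 seco acid
Product: 19 nine-membered lactone, via mixed anhydride 18 (not isolated)
Conditions: 2-methyl-6-nitrobenzoic anhydride, DMAP, Et3N, CH2Cl2 (1 mM), 25 °C, slow addition
Reagents that add atoms: none
Why: Shiina macrolactonisation, a method that tolerates medium rings, here helped by the cis-epoxide and the sp2 carbon C7, which bend the chain so that the C8 hydroxyl can reach the activated C1 carboxyl; O-acylation leaves C8 unchanged.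

Step 13
Reactants: 19 nine-membered lactone
Product: 20 C10 iodide (both epimers)
Conditions: Co(acac)2 (25 mol %), t-BuOOH, Et3SiH, CH2I2, n-PrOH, 25 °C
Reagents that add atoms: diiodomethane, ICI
Why: Mukaiyama-type hydrogen-atom-transfer hydroiodination in which a cobalt hydride delivers hydrogen to C14 of the only unhindered electron-rich alkene and the secondary C10 radical abstracts iodine from diiodomethane (Markovnikov); the C10 epimer mixture is acceptable because step 14 erases this centre.

Step 14
Reactants: 20 C10 iodide (both epimers)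
Product: 23 ten-membered hydroxy ketone, via alkylsamarium 21 (not isolated), via samarium hemiketalate 22 (not isolated)
Conditions: SmI2 (2.5 equiv), Fe(dbm)3 (2 mol %), THF, −30 → 0 °C; then pH 7 buffer
Reagents that add atoms: none
Why: SmI2, activated by catalytic tris(dibenzoylmethanato)iron, reduces the secondary C–I bond to the C10 radical and then to a configurationally labile alkylsamarium, so both iodide epimers enter one manifold. This carbanion adds to the lactone carbonyl C1 to give the bridged samarium hemiketalate (an 11-oxabicyclo[6.2.1]undecane core), and its collapse cleaves C1–O8 to leave the C1 ketone and the free C8 alkoxide. The closest known reaction type is the samarium Barbier-type intramolecular nucleophilic acyl substitution of lactones that carry an iodoalkyl group on the carbinol carbon, which gives ring-expanded hydroxy cycloalkanones. The ten-membered carbocycle is thus closed by a 5-exo-trig carbanion addition (a 1,4 O→C acyl shift) and ring expansion, not by end-to-end macrocyclisation, and the transient oxolane ring is closed in the same 5-exo mode. C10 is set under control of C8: in the bicyclic transition state the C14 methyl should sit anti to the C2–C7 bridge (trans to C7 on the oxolane), which is the 10R configuration, and the enolisable hydroxy ketone/hemiketal pair offers a thermodynamic back-up towards the same epimer. The step needs C–I reduction ahead of electron transfer to the butenolide and attack at C1 ahead of the other carbonyls; this is secured by omitting HMPA and proton donors, by the iron catalyst, and by geometry (C12 is trans to C8 across C7=C11, and the acetate carbonyl would need an eight-membered transition state).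

Step 15
Reactants: 23 ten-membered hydroxy ketone
Product: 24 target
Conditions: (E)-2-methylbut-2-enoyl chloride, DMAP, pyridine, CH2Cl2, 0 → 25 °C
Reagents that add atoms: (E)-2-methylbut-2-enoyl chloride, C/C=C(\C)C(=O)Cl
Why: DMAP-catalysed acylation of the C8 hydroxyl of the open hydroxy ketone tautomer (Curtin–Hammett over the hindered tertiary hemiketal hydroxyl) without touching C8; the E tigloyl geometry is the stable one and should be retained.

**Compound list**

1 | nerol, (2Z)-3,7-dimethylocta-2,6-dien-1-ol | CC(C)=CCC/C(C)=C\CO | starting material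
2 | (2S,3R)-2,3-epoxynerol, [(2S,3R)-3-methyl-3-(4-methylpent-3-en-1-yl)oxiran-2-yl]methanol | CC(C)=CCC[C@@]1(C)O[C@H]1CO | intermediate
3 | (2R,3R)-3-methyl-3-(4-methylpent-3-en-1-yl)oxirane-2-carbaldehyde | CC(C)=CCC[C@@]1(C)O[C@H]1C=O | intermediate
4 | methyl (2S)-oxirane-2-carboxylate (methyl (S)-glycidate) | COC(=O)[C@@H]1CO1 | starting material
5 | methyl (2S)-2-hydroxypent-4-enoate | C=CC[C@H](O)C(=O)OC | intermediate
6 | methyl (2S)-2-[(tert-butyldimethylsilyl)oxy]pent-4-enoate | C=CC[C@H](O[Si](C)(C)C(C)(C)C)C(=O)OC | intermediate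
7 | methyl 3-[(tert-butyldimethylsilyl)oxy]propanoate | COC(=O)CCO[Si](C)(C)C(C)(C)C | starting material
8 | lithium enolate of 7 | COC(O[Li])=CCO[Si](C)(C)C(C)(C)C | intermediate
9 | methyl (4S)-4-[(TBS)oxy]-2-{[(TBS)oxy]methyl}-3-oxohept-6-enoate (both C2 epimers) | C=CC[C@H](O[Si](C)(C)C(C)(C)C)C(=O)C(CO[Si](C)(C)C(C)(C)C)C(=O)OC | intermediate
10 | methyl (2Z,4S)-4-[(TBS)oxy]-2-{[(TBS)oxy]methyl}-3-{[(trifluoromethyl)sulfonyl]oxy}hepta-2,6-dienoate | C=CC[C@H](O[Si](C)(C)C(C)(C)C)/C(OS(=O)(=O)C(F)(F)F)=C(\CO[Si](C)(C)C(C)(C)C)C(=O)OC | intermediate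
11 | open (E)-γ-hydroxy enoate adduct (4R,5S,6S,8S), methyl ester with free C6 hydroxyl cis to CO2Me | CC(C)=CCC[C@@]1(C)O[C@H]1[C@@H](O)/C(=C(\C(=O)OC)CO[Si](C)(C)C(C)(C)C)[C@@H](O[Si](C)(C)C(C)(C)C)CC=C | intermediate
12 | (5S)-3-{[(TBS)oxy]methyl}-4-[(1S)-1-[(TBS)oxy]but-3-en-1-yl]-5-[(2S,3R)-3-methyl-3-(4-methylpent-3-en-1-yl)oxiran-2-yl]furan-2(5H)-one | CC(C)=CCC[C@@]1(C)O[C@H]1[C@H]1OC(=O)C(CO[Si](C)(C)C(C)(C)C)=C1[C@@H](O[Si](C)(C)C(C)(C)C)CC=C | intermediate
13 | (5S)-4-[(1S)-1-hydroxybut-3-en-1-yl]-3-(hydroxymethyl)-5-[(2S,3R)-3-methyl-3-(4-methylpent-3-en-1-yl)oxiran-2-yl]furan-2(5H)-one | CC(C)=CCC[C@@]1(C)O[C@H]1[C@H]1OC(=O)C(CO)=C1[C@@H](O)CC=C | intermediate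
14 | C13 monoacetate of 13 (C8 hydroxyl free) | CC(C)=CCC[C@@]1(C)O[C@H]1[C@H]1OC(=O)C(COC(C)=O)=C1[C@@H](O)CC=C | intermediate
15 | secondary ozonide of 14 (3,3-dimethyl-1,2,4-trioxolan-5-yl group at C1) | CC1(C)OOC(CC[C@@]2(C)O[C@H]2[C@H]2OC(=O)C(COC(C)=O)=C2[C@@H](O)CC=C)O1 | intermediate
16 | (4R,5S,6S,8S)-13-acetoxy-4,5-epoxy-8-hydroxy-1-oxo-1,10-secogermacra-7(11),10(14)-dien-12,6-olide (seco aldehyde) | O=CCC[C@@]1(C)O[C@H]1[C@H]1OC(=O)C(COC(C)=O)=C1[C@@H](O)CC=C | intermediate
17 | seco acid, the C1 carboxylic acid of 16 | OC(=O)CC[C@@]1(C)O[C@H]1[C@H]1OC(=O)C(COC(C)=O)=C1[C@@H](O)CC=C | intermediate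
18 | mixed anhydride of 17 with 2-methyl-6-nitrobenzoic acid | Cc1cccc([N+](=O)[O-])c1C(=O)OC(=O)CC[C@@]1(C)O[C@H]1[C@H]1OC(=O)C(COC(C)=O)=C1[C@@H](O)CC=C | intermediate
19 | nine-membered lactone (C1 acyl on O8) of 17, (4R,5S,6S,8S), fused to the butenolide at C6–C7, allyl group on C8 | O=C1CC[C@@]2(C)O[C@H]2[C@H]2OC(=O)C(COC(C)=O)=C2[C@H](CC=C)O1 | intermediate
20 | C10 iodide of 19 (2-iodopropyl on C8, both C10 epimers) | O=C1CC[C@@]2(C)O[C@H]2[C@H]2OC(=O)C(COC(C)=O)=C2[C@H](CC(C)I)O1 | intermediate
21 | C10 diiodosamarium alkyl derived from 20 (trivalent samarium, C10 labile) | O=C1CC[C@@]2(C)O[C@H]2[C@H]2OC(=O)C(COC(C)=O)=C2[C@H](CC(C)[Sm](I)I)O1 | intermediate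
22 | bridged samarium hemiketalate, (1R,4R,5S,6S,8S,10R)-13-acetoxy-1,8:4,5-diepoxy-1-[(diiodosamario)oxy]germacr-7(11)-en-12,6-olide | C[C@@H]1C[C@@H]2O[C@@]1(O[Sm](I)I)CC[C@@]3(C)O[C@H]3[C@H]4OC(=O)C(COC(C)=O)=C24 | intermediate
23 | (4R,5S,6S,8S,10R)-13-acetoxy-4,5-epoxy-8-hydroxy-1-oxogermacr-7(11)-en-12,6-olide | O[C@H]1C[C@@H](C)C(=O)CC[C@@]2(C)O[C@H]2[C@H]2OC(=O)C(COC(C)=O)=C12 | intermediate
24 | (4R,5S,6S,8S,10R)-13-acetoxy-4,5-epoxy-8-[(E)-2-methylbut-2-enoyloxy]-1-oxogermacr-7(11)-en-12,6-olide | C/C=C(\C)C(=O)O[C@H]1C[C@@H](C)C(=O)CC[C@@]2(C)O[C@H]2[C@H]2OC(=O)C(COC(C)=O)=C12 | target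

**Step count**

Total: 15 steps. Longest linear sequence: 13 steps (steps 3–15, from methyl (S)-glycidate 4); the nerol branch (steps 1–2) joins at step 7.

**Steps most likely to fail**

1. Step 14. Electron transfer to the butenolide, with loss of the C13 acetate or the C8 carboxylate, may outrun reduction of the C–I bond, and the alkylsamarium may be protonated before it adds to C1. The fallback sets out from aldehyde 16 and comes back at target 24. The C8 hydroxyl is tigloylated (tigloyl chloride, DMAP, pyridine) to the C8 tiglate aldehyde F1. Hydroiodination as in step 13 gives the secondary iodide F2. A Nozaki–Hiyama–Kishi-type alkylchromium addition (CrCl2, catalytic cobalt phthalocyanine, DMF, high dilution) then forms the C1–C10 bond directly, giving the ten-membered C1 carbinol F3. Dess–Martin oxidation gives the ketone F4 as a C10 epimer pair, which is equilibrated with DBU towards 24. In this fallback C10 rests on equilibration alone.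

2. Step 12. Oligomerisation may compete with closure of the strained nine-membered ring, and the C1 carboxylate may attack the oxirane carbon C4 before it is activated. The fallback sets out from aldehyde 16 and comes back at lactone 19. It is an oxidative lactonisation under N-heterocyclic carbene catalysis (triazolium salt, DBU, 3,3',5,5'-tetra-tert-butyldiphenoquinone, CH2Cl2, high dilution): the aldehyde becomes an acyl azolium that is trapped by the C8 hydroxyl, so the free γ,δ-epoxy acid is never formed. It makes no compound outside the list (F0).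

3. Step 7. Insertion and transmetalation at the hindered tetrasubstituted triflate may be slow, CrCl2 may reduce the epoxy aldehyde, and facial selectivity at C6 may erode. The fallback sets out from triflate 10 and comes back at butenolide 12. Iodide-for-triflate exchange by conjugate addition–elimination (NaI, acetone) gives the (Z)-β-iodo enoate F5. Iodine–magnesium exchange (i-PrMgCl·LiCl, THF, −40 °C) gives the alkenylmagnesium chloride F6, which is added to aldehyde 3 at −78 °C under non-chelating conditions and closes the butenolide on warming, through adduct 11.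

**Further compounds**

F1 | step 14 | C8 tiglate of seco aldehyde 16 | O=CCC[C@@]1(C)O[C@H]1[C@H]1OC(=O)C(COC(C)=O)=C1[C@@H](OC(=O)/C(C)=C/C)CC=C
F2 | step 14 | C10 iodide of F1 (both C10 epimers) | O=CCC[C@@]1(C)O[C@H]1[C@H]1OC(=O)C(COC(C)=O)=C1[C@@H](OC(=O)/C(C)=C/C)CC(C)I
F3 | step 14 | ten-membered C1 carbinol, 8-O-tigloyl (C1 and C10 epimers) | C/C=C(\C)C(=O)O[C@H]1CC(C)C(O)CC[C@@]2(C)O[C@H]2[C@H]2OC(=O)C(COC(C)=O)=C12
F4 | step 14 | C10 epimer pair of ketone 24 | C/C=C(\C)C(=O)O[C@H]1CC(C)C(=O)CC[C@@]2(C)O[C@H]2[C@H]2OC(=O)C(COC(C)=O)=C12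
F0 | step 12 | none | none
F5 | step 7 | methyl (2Z,4S)-3-iodo-4-[(TBS)oxy]-2-{[(TBS)oxy]methyl}hepta-2,6-dienoate | C=CC[C@H](O[Si](C)(C)C(C)(C)C)/C(I)=C(\CO[Si](C)(C)C(C)(C)C)C(=O)OC
F6 | step 7 | alkenylmagnesium chloride formed from F5 | C=CC[C@H](O[Si](C)(C)C(C)(C)C)/C([Mg]Cl)=C(\CO[Si](C)(C)C(C)(C)C)C(=O)OC
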